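**Retrosynthetic overview**
- Cut the central ArCH2Ar bridge: ring A comes from Mannich base 4 (as its ortho-quinone methide 8) and ring B from the free ring CH of phenol 7.
- 4 comes from ketone 3 by phenolic aminomethylation; 7 comes from ketone 6 by para-selective O-methylation.
- 3 and 6 both come from 2-methylphloroglucinol 1 by Friedel–Crafts acylation with butanoyl chloride and propanoyl chloride.
- No ring is formed: both benzene rings are bought as 1, elaborated separately into ring A and ring B, and joined last.

Assumption: the target has no stereocentre and is achiral, so no stereocontrol is needed; 1, 2 and 5 are taken as commercial.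

**Route**

Step 1
Reactants: 1 2-methylbenzene-1,3,5-triol; 2 butanoyl chloride
Product: 3 1-(2,4,6-trihydroxy-3-methylphenyl)butan-1-one
Conditions: AlCl3 (3.5 equiv), PhNO2/CH2Cl2 (1:1), 0 °C → 45 °C; then ice/2 M HCl
Reagents that add atoms: none
Why: Friedel–Crafts C-acylation of the electron-rich triol, where the two free ring positions of 1 are equivalent by symmetry and the first acyl group deactivates the ring against a second one; no stereocentre is formed.

Step 2
Reactants: 3 1-(2,4,6-trihydroxy-3-methylphenyl)butan-1-one
Product: 4 1-[3-[(dimethylamino)methyl]-2,4,6-trihydroxy-5-methylphenyl]butan-1-one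
Conditions: 37% aq. HCHO (1.05 equiv) premixed with 40% aq. Me2NH (1.3 equiv), EtOH, 0 °C → rt; product filtered off
Reagents that add atoms: formaldehyde C=O; dimethylamine CNC
Why: Phenolic Mannich reaction at the only remaining ring CH of 3, with excess amine and precipitation of the zwitterionic product holding back methylene bridging of two phenols; no stereocentre is formed.

Step 3
Reactants: 1 2-methylbenzene-1,3,5-triol; 5 propanoyl chloride
Product: 6 1-(2,4,6-trihydroxy-3-methylphenyl)propan-1-one
Conditions: AlCl3 (3.5 equiv), PhNO2/CH2Cl2 (1:1), 0 °C → 45 °C; then ice/2 M HCl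
Reagents that add atoms: none
Why: Friedel–Crafts C-acylation as in step 1, giving a single regioisomer because of the symmetry of 1; no stereocentre is formed.

Step 4
Reactants: 6 1-(2,4,6-trihydroxy-3-methylphenyl)propan-1-one
Product: 7 1-(2,6-dihydroxy-4-methoxy-3-methylphenyl)propan-1-one
Conditions: Me2SO4 (1.0 equiv), K2CO3 (1.0 equiv), acetone, 0 °C → rt
Reagents that add atoms: dimethyl sulfate COS(=O)(=O)OC
Why: Williamson-type O-methylation with limiting base, in which the 4-hydroxyl para to the ketone is the most acidic and is not held by the carbonyl like the two ortho hydroxyls, so it is alkylated first; no stereocentre is formed.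

Step 5
Reactants: 4 1-[3-[(dimethylamino)methyl]-2,4,6-trihydroxy-5-methylphenyl]butan-1-one; 7 1-(2,6-dihydroxy-4-methoxy-3-methylphenyl)propan-1-one
Product: 9 1-[3-[(2,4-dihydroxy-6-methoxy-5-methyl-3-propanoylphenyl)methyl]-2,4,6-trihydroxy-5-methylphenyl]butan-1-one, via ortho-quinone methide 8 (not isolated)
Conditions: 7 (1.3 equiv), 1,4-dioxane, 100 °C, N2 sweep
Reagents that add atoms: none
Why: Thermal elimination of dimethylamine from the Mannich base gives ortho-quinone methide 8, which is captured in a conjugate Friedel–Crafts (Michael-type) addition by the only free ring carbon of 7 and rearomatises to the achiral methylene-bridged target.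

**Compound list**

1 | 2-methylbenzene-1,3,5-triol (2-methylphloroglucinol) | Cc1c(O)cc(O)cc1O | starting material
2 | butanoyl chloride | CCCC(=O)Cl | starting material
3 | 1-(2,4,6-trihydroxy-3-methylphenyl)butan-1-one | CCCC(=O)c1c(O)cc(O)c(C)c1O | intermediate
4 | 1-[3-[(dimethylamino)methyl]-2,4,6-trihydroxy-5-methylphenyl]butan-1-one | CCCC(=O)c1c(O)c(C)c(O)c(CN(C)C)c1O | intermediate
5 | propanoyl chloride | CCC(=O)Cl | starting material
6 | 1-(2,4,6-trihydroxy-3-methylphenyl)propan-1-one | CCC(=O)c1c(O)cc(O)c(C)c1O | intermediate
7 | 1-(2,6-dihydroxy-4-methoxy-3-methylphenyl)propan-1-one | CCC(=O)c1c(O)c(C)c(OC)cc1O | intermediate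
8 | 4-butanoyl-3,5-dihydroxy-2-methyl-6-methylidenecyclohexa-2,4-dien-1-one (ortho-quinone methide) | CCCC(=O)C1=C(O)C(=C)C(=O)C(C)=C1O | intermediate
9 | 1-[3-[(2,4-dihydroxy-6-methoxy-5-methyl-3-propanoylphenyl)methyl]-2,4,6-trihydroxy-5-methylphenyl]butan-1-one | CCCC(=O)c1c(O)c(C)c(O)c(Cc2c(O)c(C(=O)CC)c(O)c(C)c2OC)c1O | target

**Totals**

Total step count: 5. Longest linear sequence: 3 steps (1 → 3 → 4 → 9, or 1 → 6 → 7 → 9).

**Steps most likely to fail, with fallbacks**

Step 4 (mono-methylation of 6) is the most likely to fail, because the ortho hydroxyls or a second methylation may compete. The fallback sets out from 6 and returns at 7. Exhaustive methylation of 6 (Me2SO4 in excess, K2CO3, acetone, reflux) gives 1-(2,4,6-trimethoxy-3-methylphenyl)propan-1-one F1. AlCl3 (excess) in chlorobenzene at 80 °C then cleaves only the two methoxy groups ortho to the ketone by carbonyl-directed chelation, leaving the para methoxy group and giving 7.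

Step 5 (cross-coupling) is next, because quinone methide 8 may attack a second molecule of 4 at the substituted carbon and give symmetrical dimers. The fallback reverses the roles; it sets out from 7 (with 3 as partner) and returns at 9. A Mannich reaction of 7 (aq. HCHO, aq. Me2NH, EtOH, rt) at its only free ring position gives 1-[3-[(dimethylamino)methyl]-2,6-dihydroxy-4-methoxy-5-methylphenyl]propan-1-one F2. Heating F2 with 3 in 1,4-dioxane releases dimethylamine and forms in the flask 3-hydroxy-5-methoxy-4-methyl-6-methylidene-2-propanoylcyclohexa-2,4-dien-1-one F3. The more nucleophilic triol 3 adds to F3 at its free ring carbon to give 9.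

Step 2 (Mannich reaction of 3) is third, because 3 is reactive enough that it may be bridged by formaldehyde before the amine is incorporated. The fallback sets out from 3 and returns at 9, bypassing 4. Lederer–Manasse hydroxymethylation of 3 (excess aq. HCHO, dilute aq. KOH, 0 °C, careful acidification and extraction) gives 1-[2,4,6-trihydroxy-3-(hydroxymethyl)-5-methylphenyl]butan-1-one F4, which is used crude. With catalytic TsOH in 1,4-dioxane at rt in the presence of 7 (1.5 equiv), F4 loses water to the same quinone methide 8, and 7 adds to it to give 9.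

Further compounds
F1 | step 4 | 1-(2,4,6-trimethoxy-3-methylphenyl)propan-1-one | CCC(=O)c1c(OC)cc(OC)c(C)c1OC
F2 | step 5 | 1-[3-[(dimethylamino)methyl]-2,6-dihydroxy-4-methoxy-5-methylphenyl]propan-1-one | CCC(=O)c1c(O)c(C)c(OC)c(CN(C)C)c1O
F3 | step 5 | 3-hydroxy-5-methoxy-4-methyl-6-methylidene-2-propanoylcyclohexa-2,4-dien-1-one | CCC(=O)C1=C(O)C(C)=C(OC)C(=C)C1=O
F4 | step 2 | 1-[2,4,6-trihydroxy-3-(hydroxymethyl)-5-methylphenyl]butan-1-one | CCCC(=O)c1c(O)c(C)c(O)c(CO)c1O
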